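The benzodioxane is opened at the C7–O3 bond and the C7–C8 bond is traced back to an acylation, so that C8, the dioxane carbon that carries CH2OH and is bonded to O4 of the pyrogallol ring, sits between a C7 aryl ketone and a C9 ester. That position epimerises freely, and the key step uses this: one asymmetric transfer hydrogenation with dynamic kinetic resolution turns the racemic α-aryloxy-β-ketoester, built from three achiral commercial pieces, into a single syn hydroxy ester with both stereocentres of the target. Because O4 is flanked by the equivalent O3 and O5, the later acid closure onto C7 has no regiochemical choice.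

Key step: step 4

Numbering: lignan numbering is used; C7 carries the trimethoxyphenyl ring, C8 carries C9 (CH2OH), and O3, O4, O5 are the oxygens of the pyrogallol ring with O4 para to the side chain.

Assumption: the (R,R)-TsDPEN-type catalyst is taken to follow the usual aryl ketone model, which corresponds to 7S here; if the first run shows the opposite sense, the (S,S) catalyst is used and nothing else changes.

Step 1
Reactants: 1 3,4,5-trihydroxybenzaldehyde; 2 methyl (triphenylphosphoranylidene)acetate
Product: 3 methyl (E)-3-(3,4,5-trihydroxyphenyl)prop-2-enoate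
Conditions: 2 (1.5 equiv), THF, 60 °C, argon
Reagents that add atoms: none
Why: Wittig olefination with an ester-stabilised ylide, which tolerates free phenols when used in slight excess and gives the E-alkene as is usual with aromatic aldehydes.

Step 2
Reactants: 3 methyl (E)-3-(3,4,5-trihydroxyphenyl)prop-2-enoate; 4 methyl bromoacetate
Product: 6 methyl (E)-3-[4-(2-methoxy-2-oxoethoxy)-3,5-bis(methoxymethoxy)phenyl]prop-2-enoate, via mono-alkylated diphenol 5 (not isolated)
Conditions: KHCO3 (1.1 equiv), 4 (1.0 equiv), DMF, rt to 40 °C, argon; then iPr2NEt (4 equiv), MOMCl (3 equiv), 0 °C to rt, same flask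
Reagents that add atoms: chloromethyl methyl ether (MOMCl), COCCl
Why: Williamson etherification followed by MOM acetal protection, in which the 4-OH para to the acrylate is the most acidic phenol and the only one ionised by one equivalent of hydrogencarbonate, and capping the two equivalent flanking phenols in the same flask keeps them from lactonising onto the new ester.

Step 3
Reactants: 6 methyl (E)-3-[4-(2-methoxy-2-oxoethoxy)-3,5-bis(methoxymethoxy)phenyl]prop-2-enoate; 7 3,4,5-trimethoxybenzoyl chloride
Product: 8 racemic methyl 2-{4-[(E)-3-methoxy-3-oxoprop-1-enyl]-2,6-bis(methoxymethoxy)phenoxy}-3-oxo-3-(3,4,5-trimethoxyphenyl)propanoate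
Conditions: LiHMDS (2.1 equiv), THF, −78 °C; then 7 (1.0 equiv), −78 °C; aq NH4Cl
Reagents that add atoms: none
Why: Crossed Claisen condensation (C-acylation of an ester lithium enolate) that forms C7–C8, in which the aryloxyacetate CH2 is the only enolisable position, the second equivalent of the hindered amide takes up the acidic β-ketoester as it forms, and at −78 °C the enolate should react with the acid chloride far faster than with the electron-rich cinnamate.

Step 4
Reactants: 8 racemic methyl 2-aryloxy-3-oxo-3-(3,4,5-trimethoxyphenyl)propanoate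
Product: 9 methyl (2R,3S)-3-hydroxy-2-{4-[(E)-3-methoxy-3-oxoprop-1-enyl]-2,6-bis(methoxymethoxy)phenoxy}-3-(3,4,5-trimethoxyphenyl)propanoate (syn)
Conditions: tethered Cp*Rh(III)–(R,R)-TsDPEN chloride complex (1 mol%), HCO2H/Et3N (5:2), CH2Cl2, 30 °C; any anti isomer removed by chromatography
Reagents that add atoms: none
Why: Proposed new method: the closest known reaction is the transfer-hydrogenative dynamic kinetic resolution of α-alkoxy-β-ketoesters of aryl ketones, which gives syn α-alkoxy-β-hydroxy esters, and it is extended here to an α-aryloxy group that carries two ortho substituents. The metal hydride and the N–H of the sulfonyldiamine ligand transfer H− and H+ to the C7 ketone through an outer-sphere six-membered transition state, so the only new bond is C7–H and no ring is closed. C7 is set by the catalyst: the CH/π contact between the cyclopentadienyl ligand and the trimethoxyphenyl ring fixes the ketone face, which should give 7S with the (R,R) ligand. C8 is set by matching: its proton, flanked by ketone, ester and aryloxy oxygen, exchanges quickly in the formate/amine buffer, and only the enantiomer that can hold the C8–OAr bond anti to the incoming hydride (polar Felkin–Anh arrangement, no chelating metal) is reduced fast, which leads to the syn (2R,3S) isomer. The step needs ketone-face selectivity, syn over anti selectivity and racemisation faster than reduction; the aryl ketone, the acidity of C8–H and the bulk of the 2,6-disubstituted aryloxy group, which slows the mismatched enantiomer further, should secure them, while the MOM ethers and the electron-rich cinnamate are inert to the formate conditions.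

Step 5
Reactants: 9 methyl (2R,3S)-2-aryloxy-3-hydroxy-3-(3,4,5-trimethoxyphenyl)propanoate
Product: 10 methyl (E)-3-[4-{[(1S,2S)-1,3-dihydroxy-1-(3,4,5-trimethoxyphenyl)propan-2-yl]oxy}-3,5-bis(methoxymethoxy)phenyl]prop-2-enoate (threo, 7S,8S)
Conditions: NaBH4 (3 equiv), THF/MeOH (4:1), 0 °C to rt; product recrystallised
Reagents that add atoms: none
Why: Chemoselective borohydride reduction of an activated ester, in which the α-aryloxy ester next to the C7 alkoxide is reduced far faster than the conjugated cinnamate ester and neither stereocentre is touched.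

Step 6
Reactants: 10 threo-(7S,8S) diol with two MOM ethers
Product: 12 methyl (E)-3-[(2S,3S)-8-hydroxy-2-(hydroxymethyl)-3-(3,4,5-trimethoxyphenyl)-2,3-dihydro-1,4-benzodioxin-6-yl]prop-2-enoate (trans, 7S,8S), via deprotected diphenol diol 11 (not isolated)
Conditions: HCl (0.5 M in MeOH), rt; evaporate; then TfOH (10 mol%), HFIP/CH2Cl2 (1:1), 0.005 M, 0 °C to rt
Reagents that add atoms: none
Why: Acetal cleavage followed by acid-catalysed dehydrative etherification (SN1), in which methanolic HCl removes both MOM groups as volatile dimethoxymethane and triflic acid in non-nucleophilic HFIP then ionises the only modestly stabilised C7 benzylic alcohol to a cation that either of the two equivalent flanking phenols captures in a 6-exo-trig closure, re-forming C7 trans to the untouched C8 substituent (aryl and CH2OH both equatorial), which is the 7S configuration.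

Step 7
Reactants: 12 trans-(7S,8S)-benzodioxane methyl cinnamate
Product: 13 (E)-3-[(2S,3S)-8-hydroxy-2-(hydroxymethyl)-3-(3,4,5-trimethoxyphenyl)-2,3-dihydro-1,4-benzodioxin-6-yl]prop-2-en-1-ol
Conditions: DIBAL-H (6 equiv), CH2Cl2/THF, −78 to −20 °C; Rochelle salt
Reagents that add atoms: none
Why: DIBAL 1,2-reduction of an α,β-unsaturated ester to the allylic alcohol, in which the first equivalents are consumed by the phenol and the C9 hydroxyl as inert aluminium alkoxides and the aryl ether bonds of the dioxane ring are not affected at low temperature.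

Step 8
Reactants: 13 benzodioxane cinnamyl alcohol
Product: 14 (E)-3-[(2S,3S)-8-hydroxy-2-(hydroxymethyl)-3-(3,4,5-trimethoxyphenyl)-2,3-dihydro-1,4-benzodioxin-6-yl]prop-2-enal (target CNP0241953.1)
Conditions: activated MnO2 (15 equiv), EtOAc, rt
Reagents that add atoms: none
Why: Manganese dioxide oxidation, which is selective for the allylic (cinnamyl) alcohol and should leave the saturated C9 alcohol, the phenol and the E-alkene unchanged.

Compound list
1 | 3,4,5-trihydroxybenzaldehyde | O=Cc1cc(O)c(O)c(O)c1 | starting material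
2 | methyl (triphenylphosphoranylidene)acetate | COC(=O)C=P(c1ccccc1)(c1ccccc1)c1ccccc1 | starting material
3 | methyl (E)-3-(3,4,5-trihydroxyphenyl)prop-2-enoate | COC(=O)/C=C/c1cc(O)c(O)c(O)c1 | intermediate
4 | methyl bromoacetate | COC(=O)CBr | starting material
5 | methyl (E)-3-[3,5-dihydroxy-4-(2-methoxy-2-oxoethoxy)phenyl]prop-2-enoate | COC(=O)COc1c(O)cc(/C=C/C(=O)OC)cc1O | intermediate
6 | methyl (E)-3-[4-(2-methoxy-2-oxoethoxy)-3,5-bis(methoxymethoxy)phenyl]prop-2-enoate | COCOc1cc(/C=C/C(=O)OC)cc(OCOC)c1OCC(=O)OC | intermediate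
7 | 3,4,5-trimethoxybenzoyl chloride | COc1cc(C(=O)Cl)cc(OC)c1OC | starting material
8 | racemic methyl 2-{4-[(E)-3-methoxy-3-oxoprop-1-enyl]-2,6-bis(methoxymethoxy)phenoxy}-3-oxo-3-(3,4,5-trimethoxyphenyl)propanoate | COc1cc(C(=O)C(Oc2c(OCOC)cc(/C=C/C(=O)OC)cc2OCOC)C(=O)OC)cc(OC)c1OC | intermediate
9 | methyl (2R,3S)-3-hydroxy-2-{4-[(E)-3-methoxy-3-oxoprop-1-enyl]-2,6-bis(methoxymethoxy)phenoxy}-3-(3,4,5-trimethoxyphenyl)propanoate | COc1cc([C@H](O)[C@H](C(=O)OC)Oc2c(OCOC)cc(/C=C/C(=O)OC)cc2OCOC)cc(OC)c1OC | intermediate
10 | methyl (E)-3-[4-{[(1S,2S)-1,3-dihydroxy-1-(3,4,5-trimethoxyphenyl)propan-2-yl]oxy}-3,5-bis(methoxymethoxy)phenyl]prop-2-enoate | COc1cc([C@H](O)[C@H](CO)Oc2c(OCOC)cc(/C=C/C(=O)OC)cc2OCOC)cc(OC)c1OC | intermediate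
11 | methyl (E)-3-[4-{[(1S,2S)-1,3-dihydroxy-1-(3,4,5-trimethoxyphenyl)propan-2-yl]oxy}-3,5-dihydroxyphenyl]prop-2-enoate | COc1cc([C@H](O)[C@H](CO)Oc2c(O)cc(/C=C/C(=O)OC)cc2O)cc(OC)c1OC | intermediate
12 | methyl (E)-3-[(2S,3S)-8-hydroxy-2-(hydroxymethyl)-3-(3,4,5-trimethoxyphenyl)-2,3-dihydro-1,4-benzodioxin-6-yl]prop-2-enoate | COc1cc([C@@H]2Oc3cc(/C=C/C(=O)OC)cc(O)c3O[C@H]2CO)cc(OC)c1OC | intermediate
13 | (E)-3-[(2S,3S)-8-hydroxy-2-(hydroxymethyl)-3-(3,4,5-trimethoxyphenyl)-2,3-dihydro-1,4-benzodioxin-6-yl]prop-2-en-1-ol | COc1cc([C@@H]2Oc3cc(/C=C/CO)cc(O)c3O[C@H]2CO)cc(OC)c1OC | intermediate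
14 | (E)-3-[(2S,3S)-8-hydroxy-2-(hydroxymethyl)-3-(3,4,5-trimethoxyphenyl)-2,3-dihydro-1,4-benzodioxin-6-yl]prop-2-enal | COc1cc([C@@H]2Oc3cc(/C=C/C=O)cc(O)c3O[C@H]2CO)cc(OC)c1OC | target

Total step count: 8. Longest linear sequence: 8 steps (from 1).

Steps most likely to fail

1. Step 4. Hydride transfer to the crowded ketone may be slow or poorly discriminating, giving low syn/anti or facial selectivity, or racemisation at C8 may not keep pace with reduction. The fallback is an auxiliary-controlled glycolate aldol reaction, which sets out from 6 and comes back at 10. Selective saponification of the activated aryloxyacetate ester of 6 (LiOH, 1 equiv, THF/water, 0 °C; the conjugated cinnamate ester reacts much more slowly) should give the aryloxyacetic acid F1. Activation with pivaloyl chloride and Et3N gives the mixed pivalic anhydride F2, which acylates (R)-4-benzyloxazolidin-2-one in the presence of LiCl to give the N-(aryloxyacetyl)oxazolidinone F3. Boron-mediated syn aldol addition (Bu2BOTf, iPr2NEt, CH2Cl2, −78 to 0 °C) to 3,4,5-trimethoxybenzaldehyde through the Z-enolate and a closed chair transition state should give the (2R,3S) syn aldol adduct F4. Reductive removal of the auxiliary with NaBH4 in THF/water then gives diol 10 directly.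

2. Step 6. The C7 cation may lose the C8 proton or fragment, as in acidolysis of arylglycerol aryl ethers, or may oligomerise instead of closing, and trans selectivity may be incomplete. The fallback is a stereospecific double inversion with known Mitsunobu chemistry, which sets out from 10 and comes back at 13. Pivaloyl chloride in pyridine should acylate only the primary alcohol to give the 9-O-pivalate F5. Mitsunobu inversion at C7 (PPh3, DIAD, 4-nitrobenzoic acid) gives the (7R,8S) 4-nitrobenzoate F6, and K2CO3 in methanol at 0 °C removes the nitrobenzoate to give the erythro alcohol F7. Dilute methanolic HCl at 0 °C to rt, too weak to ionise C7, removes the MOM groups to give the erythro diphenol F8. Intramolecular Mitsunobu etherification under high dilution closes the ring with inversion at C7 to give the trans-benzodioxane pivalate F9. The DIBAL conditions of step 7 then cleave the pivalate and reduce the cinnamate in one operation to give 13.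

3. Step 3. The enolate may add to the cinnamate of a second molecule, or the product enolate may be acylated again on oxygen or carbon. The fallback is an aldol addition followed by oxidation, which sets out from 6 and comes back at 8. The lithium enolate of 6 (LiHMDS, 1.1 equiv, THF, −78 °C) is added to 3,4,5-trimethoxybenzaldehyde to give the racemic β-hydroxy ester F10 as a syn/anti mixture. Dess–Martin periodinane (CH2Cl2, NaHCO3) should oxidise both diastereomers to the same ketoester 8.

Further compounds
F1 | step 4 | 2-{4-[(E)-3-methoxy-3-oxoprop-1-enyl]-2,6-bis(methoxymethoxy)phenoxy}acetic acid | OC(=O)COc1c(OCOC)cc(/C=C/C(=O)OC)cc1OCOC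
F2 | step 4 | mixed anhydride of F1 with pivalic acid | CC(C)(C)C(=O)OC(=O)COc1c(OCOC)cc(/C=C/C(=O)OC)cc1OCOC
F3 | step 4 | (R)-4-benzyl-3-(aryloxyacetyl)oxazolidin-2-one | O=C1OC[C@@H](Cc2ccccc2)N1C(=O)COc3c(OCOC)cc(/C=C/C(=O)OC)cc3OCOC
F4 | step 4 | (4R)-4-benzyl-3-[(2R,3S)-2-aryloxy-3-hydroxy-3-(3,4,5-trimethoxyphenyl)propanoyl]oxazolidin-2-one (syn aldol adduct) | O=C1OC[C@@H](Cc2ccccc2)N1C(=O)[C@H](Oc3c(OCOC)cc(/C=C/C(=O)OC)cc3OCOC)[C@@H](O)c4cc(OC)c(OC)c(OC)c4
F5 | step 6 | 9-O-pivalate of threo-(7S,8S) diol 10 | COc1cc([C@H](O)[C@H](COC(=O)C(C)(C)C)Oc2c(OCOC)cc(/C=C/C(=O)OC)cc2OCOC)cc(OC)c1OC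
F6 | step 6 | (7R,8S) 7-O-(4-nitrobenzoate) 9-O-pivalate | COc1cc([C@@H](OC(=O)c2ccc(cc2)[N+](=O)[O-])[C@H](COC(=O)C(C)(C)C)Oc3c(OCOC)cc(/C=C/C(=O)OC)cc3OCOC)cc(OC)c1OC
F7 | step 6 | erythro-(7R,8S) alcohol 9-O-pivalate with two MOM ethers | COc1cc([C@@H](O)[C@H](COC(=O)C(C)(C)C)Oc2c(OCOC)cc(/C=C/C(=O)OC)cc2OCOC)cc(OC)c1OC
F8 | step 6 | erythro-(7R,8S) alcohol 9-O-pivalate with both phenols free | COc1cc([C@@H](O)[C@H](COC(=O)C(C)(C)C)Oc2c(O)cc(/C=C/C(=O)OC)cc2O)cc(OC)c1OC
F9 | step 6 | trans-(7S,8S)-benzodioxane methyl cinnamate 9-O-pivalate | COc1cc([C@@H]2Oc3cc(/C=C/C(=O)OC)cc(O)c3O[C@H]2COC(=O)C(C)(C)C)cc(OC)c1OC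
F10 | step 3 | racemic methyl 2-aryloxy-3-hydroxy-3-(3,4,5-trimethoxyphenyl)propanoate, syn/anti mixture | COc1cc(C(O)C(Oc2c(OCOC)cc(/C=C/C(=O)OC)cc2OCOC)C(=O)OC)cc(OC)c1OC
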